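## Retrosynthetic overview

1. Ring labels: A is the benzo ring of the chroman, B the 2-aryl ring, C the pyran ring, D the phloroglucinol ring. The last operation is hydrogenolysis of the two benzyl ethers on rings A and B.
2. Key disconnection: the C(=O)–CH2 bond of the dodecanoyl chain. It is made by rhodium-catalysed, phenoxide-directed hydroacylation of undec-1-ene with the ring D aldehyde. Eleven carbons and the ketone arrive in one by-product-free operation on three unprotected phenols.
3. Enabling feature: the O–H groups on C2 and C6 of ring D, ortho to the acyl-bearing C1. As a phenoxide, either one ties rhodium to the formyl carbon in a five-membered chelate (Rh, O, C2 or C6, C1, acyl C).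
4. The C4 (ring C)–C3 (ring D) bond comes from Friedel–Crafts capture of the flavan-4-yl cation by 2,4,6-trihydroxybenzaldehyde, trans to the C2 aryl group. C2 is set by asymmetric 1,4-addition of the ring B boronic acid to 7-benzyloxychromone.
5. Ring order: rings A and C are bought together as 7-hydroxychromone, ring B is attached next, and ring D after it. No ring is closed in the route.

Key step: step 5

Assumption: in step 2 the (S)-configured biaryl bisphosphine is taken to deliver the aryl group to the same enone face as it does with 2-cyclohexenone, which corresponds to (2S) in the flavanone; should the sense be reversed on the chromone, the (R)-ligand is used with no other change.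

## Route

Step 1
Reactants: 1 7-hydroxy-4H-chromen-4-one (7-hydroxychromone)
Product: 2 7-(benzyloxy)-4H-chromen-4-one
Conditions: BnBr (1.1 equiv), K2CO3 (1.5 equiv), acetone, reflux
Reagents that add atoms: benzyl bromide, BrCc1ccccc1
Why: Williamson ether synthesis, in which the acidic C7 phenol (a vinylogous acid of the pyranone carbonyl) is alkylated by benzyl bromide under carbonate conditions that leave the pyranone ring intact, with no stereocenter involved.

Step 2
Reactants: 2 7-(benzyloxy)-4H-chromen-4-one; 3 [4-(benzyloxy)phenyl]boronic acid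
Product: 4 (2S)-7-(benzyloxy)-2-[4-(benzyloxy)phenyl]chroman-4-one
Conditions: 3 (1.5 equiv), [RhCl(C2H4)2]2 (1.5 mol %), (S)-MeO-F12-BIPHEP [(S)-2,2'-bis[bis(3,4,5-trifluorophenyl)phosphino]-6,6'-dimethoxybiphenyl] (3.3 mol %), aq KOH (10 mol %), toluene, rt
Reagents that add atoms: none
Why: Hayashi–Miyaura asymmetric 1,4-addition, a reaction type established for chromones, in which the aryl rhodium species formed by transmetalation inserts the C2=C3 bond, the (S)-bisphosphine leaves only one enone face open so that C2 is set as (S), and the electron-poor ligand keeps the reaction fast at room temperature so that ring opening and 1,2-addition should stay behind.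

Step 3
Reactants: 4 (2S)-7-(benzyloxy)-2-[4-(benzyloxy)phenyl]chroman-4-one
Product: 5 (2S,4S)-7-(benzyloxy)-2-[4-(benzyloxy)phenyl]chroman-4-ol (2,4-cis)
Conditions: NaBH4, THF/MeOH, 0 °C
Reagents that add atoms: none
Why: Borohydride reduction of a flavanone, in which hydride attacks C4 axially on the half-chair that holds the C2 aryl group equatorial and should give the 2,4-cis alcohol (4S), a center that is erased in the next step, while the fully etherified flavanone should not racemise by retro-oxa-Michael opening at this temperature.

Step 4
Reactants: 5 (2S,4S)-7-(benzyloxy)-2-[4-(benzyloxy)phenyl]chroman-4-ol; 6 2,4,6-trihydroxybenzaldehyde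
Product: 8 3-[(2S,4R)-7-(benzyloxy)-2-[4-(benzyloxy)phenyl]chroman-4-yl]-2,4,6-trihydroxybenzaldehyde, via flavan-4-yl cation 7 (not isolated)
Conditions: 6 (3 equiv), TsOH·H2O (10 mol %), 1,4-dioxane/CH2Cl2, 0 °C to rt
Reagents that add atoms: none
Why: Friedel–Crafts alkylation, in which mild acid ionises the C4 alcohol to a cation stabilised by O1 (ortho) and the C7 benzyloxy group (para), one of the two equivalent free carbons of ring D attacks it along the pseudo-axial trajectory of the half-chair with the C2 aryl group equatorial so that C4 is set (R) and trans to C2, and the excess of 6 suppresses a second alkylation.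

Step 5
Reactants: 8 3-[(2S,4R)-7-(benzyloxy)-2-[4-(benzyloxy)phenyl]chroman-4-yl]-2,4,6-trihydroxybenzaldehyde; 9 undec-1-ene
Product: 10 1-{3-[(2S,4R)-7-(benzyloxy)-2-[4-(benzyloxy)phenyl]chroman-4-yl]-2,4,6-trihydroxyphenyl}dodecan-1-one
Conditions: 9 (2 equiv), [Rh(cod)Cl]2 (2.5 mol %), (Ra,R,R)-SIPHOS-PE (spirobiindanediol phosphoramidite of bis(1-phenylethyl)amine, 5.5 mol %), K3PO4 (10 mol %), 1,2-dichloroethane, 70 °C
Reagents that add atoms: none
Why: Catalytic K3PO4 turns a ring D phenol ortho to the formyl group into a phenoxide that binds monovalent rhodium, oxidative addition of the formyl C–H bond gives an acyl hydride of trivalent rhodium held in a five-membered chelate (Rh, O, aryl C–O, aryl C1, acyl C), undec-1-ene inserts into Rh–H with the metal on the terminal carbon, and reductive elimination forms the C(=O)–CH2 bond. The closest known reaction type is the phenoxide-directed, linear-selective rhodium/phosphoramidite hydroacylation of unactivated 1-alkenes with salicylaldehydes, which is known on aldehydes that carry further free phenols and substituents at both ortho positions. No ring is closed and no stereocenter is created, and C2 and C4 of ring C are spectators because neither carries an acidic hydrogen or a leaving group under the weakly basic conditions. The step needs linear over branched insertion, hydroacylation over decarbonylation, and reaction at the formyl C–H bond alone among three free phenols and two benzyl ethers. The bulky spiro phosphoramidite makes branched insertion reversible and unproductive, the chelate holds the acyl group against CO extrusion, and only the two ortho O–H groups can form the chelate, both leading to the same product, most likely through the less hindered C6–OH. In one redox-neutral operation without by-product the step brings in eleven of the thirty-three carbons and places the aryl ketone at its final oxidation level, in place of a protection, organometallic addition, oxidation and deprotection sequence on ring D.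

Step 6
Reactants: 10 1-{3-[(2S,4R)-7-(benzyloxy)-2-[4-(benzyloxy)phenyl]chroman-4-yl]-2,4,6-trihydroxyphenyl}dodecan-1-one
Product: 11 (+)-myristinin A, 1-{2,4,6-trihydroxy-3-[(2S,4R)-7-hydroxy-2-(4-hydroxyphenyl)chroman-4-yl]phenyl}dodecan-1-one
Conditions: H2 (1 atm), Pd(OH)2/C, EtOAc/MeOH, rt
Reagents that add atoms: none
Why: Catalytic hydrogenolysis of aryl benzyl ethers, in which the two O–CH2Ph bonds should be cleaved much faster than the cyclic C2–O1 benzylic ether or the doubly hydrogen-bonded aryl ketone react, so that both stereocenters and the acyl group persist.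

## Compound list

1 | 7-hydroxy-4H-chromen-4-one (7-hydroxychromone) | O=c1ccoc2cc(O)ccc12 | starting material
2 | 7-(benzyloxy)-4H-chromen-4-one | O=c1ccoc2cc(OCc3ccccc3)ccc12 | intermediate
3 | [4-(benzyloxy)phenyl]boronic acid | OB(O)c1ccc(OCc2ccccc2)cc1 | starting material
4 | (2S)-7-(benzyloxy)-2-[4-(benzyloxy)phenyl]chroman-4-one | O=C1C[C@@H](c2ccc(OCc3ccccc3)cc2)Oc2cc(OCc3ccccc3)ccc12 | intermediate
5 | (2S,4S)-7-(benzyloxy)-2-[4-(benzyloxy)phenyl]chroman-4-ol | O[C@H]1C[C@@H](c2ccc(OCc3ccccc3)cc2)Oc2cc(OCc3ccccc3)ccc12 | intermediate
6 | 2,4,6-trihydroxybenzaldehyde | O=Cc1c(O)cc(O)cc1O | starting material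
7 | (2S)-7-(benzyloxy)-2-[4-(benzyloxy)phenyl]chroman-4-ylium (flavan-4-yl cation, not isolated) | [CH+]1C[C@@H](c2ccc(OCc3ccccc3)cc2)Oc2cc(OCc3ccccc3)ccc12 | intermediate
8 | 3-[(2S,4R)-7-(benzyloxy)-2-[4-(benzyloxy)phenyl]chroman-4-yl]-2,4,6-trihydroxybenzaldehyde | O=Cc1c(O)cc(O)c([C@@H]2C[C@@H](c3ccc(OCc4ccccc4)cc3)Oc3cc(OCc4ccccc4)ccc32)c1O | intermediate
9 | undec-1-ene | C=CCCCCCCCCC | starting material
10 | 1-{3-[(2S,4R)-7-(benzyloxy)-2-[4-(benzyloxy)phenyl]chroman-4-yl]-2,4,6-trihydroxyphenyl}dodecan-1-one | CCCCCCCCCCCC(=O)c1c(O)cc(O)c([C@@H]2C[C@@H](c3ccc(OCc4ccccc4)cc3)Oc3cc(OCc4ccccc4)ccc32)c1O | intermediate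
11 | (+)-myristinin A | CCCCCCCCCCCC(=O)c1c(O)cc(O)c([C@@H]2C[C@@H](c3ccc(O)cc3)Oc3cc(O)ccc32)c1O | target

## Step count and risks

Total step count: 6. Longest linear sequence: 6 (from 1 to 11).

Steps most likely to fail:

**Step 5.** Three processes are the risks:
- Oxidative addition of the electron-rich, strongly hydrogen-bonded formyl C–H bond may be slow.
- The acyl rhodium hydride may lose CO and poison the catalyst.
- The alkene may isomerise to unreactive internal positions.

Fallback (polar addition and reoxidation in place of C–H activation): setting out from 8, the three ring D phenols are benzylated (BnBr, K2CO3, DMF) to the pentabenzyl ether aldehyde F1. Undecylmagnesium bromide is added (THF, 0 °C) to give the epimeric carbinols F2. Dess–Martin oxidation gives the pentabenzyl ether ketone F3. Hydrogenolysis of all five benzyl ethers under the conditions of step 6 comes back to the route at 11.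

**Step 4.** The formyl-deactivated nucleophile may capture the cation too slowly. Then loss of a proton from C3, self-alkylation on ring A, a second alkylation of ring D, or erosion of facial selectivity through reversible ionisation could take over.

Fallback (order of the two ring D bond formations reversed): setting out from 5, the cation is trapped at lower temperature with excess unsubstituted benzene-1,3,5-triol (TsOH·H2O cat., dioxane/CH2Cl2). This far stronger nucleophile should give the 2,4-trans 4-(2,4,6-trihydroxyphenyl)flavan F4. Vilsmeier–Haack reaction (POCl3, DMF, EtOAc, 0 °C) at one of the two equivalent free carbons of ring D gives the aryl iminium chloride F5. Aqueous hydrolysis of F5 comes back to the route at 8.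

**Step 2.** The risks are:
- incomplete facial discrimination with the electron-rich boronic acid;
- protodeboronation;
- over-addition to the product carbonyl;
- base-induced ring opening with loss of configuration.

Fallback (stereochemistry set by resolution during carbonyl reduction instead of during C–C bond formation): setting out from 2 and 3, the 1,4-addition is run without a chiral ligand ([Rh(OH)(cod)]2, aqueous dioxane) to the racemic flavanone F6. A Noyori asymmetric transfer hydrogenation follows as a kinetic resolution (RuCl(p-cymene)[(S,S)-TsDPEN], HCO2H/Et3N, rt, stopped at half conversion). The catalyst preference for the (4S) alcohol and the substrate preference for the cis alcohol coincide only for the (2S) enantiomer. The alcohol is separated from unreacted ketone and comes back to the route at 5.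

## Further compounds

F1 | step 5 | 2,4,6-tris(benzyloxy)-3-[(2S,4R)-7-(benzyloxy)-2-[4-(benzyloxy)phenyl]chroman-4-yl]benzaldehyde | O=Cc1c(OCc5ccccc5)cc(OCc6ccccc6)c([C@@H]2C[C@@H](c3ccc(OCc4ccccc4)cc3)Oc3cc(OCc4ccccc4)ccc32)c1OCc7ccccc7
F2 | step 5 | 1-{2,4,6-tris(benzyloxy)-3-[(2S,4R)-7-(benzyloxy)-2-[4-(benzyloxy)phenyl]chroman-4-yl]phenyl}dodecan-1-ol (both carbinol epimers) | CCCCCCCCCCCC(O)c1c(OCc5ccccc5)cc(OCc6ccccc6)c([C@@H]2C[C@@H](c3ccc(OCc4ccccc4)cc3)Oc3cc(OCc4ccccc4)ccc32)c1OCc7ccccc7
F3 | step 5 | 1-{2,4,6-tris(benzyloxy)-3-[(2S,4R)-7-(benzyloxy)-2-[4-(benzyloxy)phenyl]chroman-4-yl]phenyl}dodecan-1-one | CCCCCCCCCCCC(=O)c1c(OCc5ccccc5)cc(OCc6ccccc6)c([C@@H]2C[C@@H](c3ccc(OCc4ccccc4)cc3)Oc3cc(OCc4ccccc4)ccc32)c1OCc7ccccc7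
F4 | step 4 | 2-[(2S,4R)-7-(benzyloxy)-2-[4-(benzyloxy)phenyl]chroman-4-yl]benzene-1,3,5-triol | Oc1cc(O)c([C@@H]2C[C@@H](c3ccc(OCc4ccccc4)cc3)Oc3cc(OCc4ccccc4)ccc32)c(O)c1
F5 | step 4 | N-{3-[(2S,4R)-7-(benzyloxy)-2-[4-(benzyloxy)phenyl]chroman-4-yl]-2,4,6-trihydroxybenzylidene}-N-methylmethanaminium chloride | C[N+](C)=Cc1c(O)cc(O)c([C@@H]2C[C@@H](c3ccc(OCc4ccccc4)cc3)Oc3cc(OCc4ccccc4)ccc32)c1O.[Cl-]
F6 | step 2 | rac-7-(benzyloxy)-2-[4-(benzyloxy)phenyl]chroman-4-one | O=C1CC(c2ccc(OCc3ccccc3)cc2)Oc2cc(OCc3ccccc3)ccc12
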